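The data were generated by integration for substances that don't exist, noise included.

One charge of coupling partner is the unit here, and the partner I reckon with below is counted as a fraction of it.

| setting | winter | noon | alder | birch | oak | larch |
|---|---|---|---|---|---|---|
| starting material | 0.098 M | 0.098 M | 0.098 M | 0.098 M (fed, over 6.0 min) | 0.098 M | 0.098 M |
| coupling partner | 0.49 M | 0.24 M | 0.490 M | 0.490 M | 0.490 M (fed, over 6.0 min) | 0.490 M |
| temperature | 50 °C | 50 °C |  |  | 50 °C | 50 °C |
| remark | run made earlier | run made earlier | everything together at the start at 30 °C, warmed to 50 °C at 6.0 min | the addition at 30 °C, then warmed to 50 °C; the feed brings no volume worth counting | all else is in the flask from the start; the feed brings no volume worth counting | everything together at the start |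
| time |  |  | 15 min | 15 min | 15 min | 15 min |

winter run (percent of the starting material charged)

| time / min | target / % | side product A / % | starting material / % |
|---|---|---|---|
| 1.00 | 2 | 3 | 69 |
| 3.00 | 8 | 10 | 38 |
| 5.00 | 11 | 12 | 29 |
| 8.00 | 9 | 19 | 16 |
| 12.0 | 15 | 19 | 11 |
| 15.0 | 10 | 26 | 8 |

noon run (percent of the starting material charged)

| time / s | target / % | side product A / % | starting material / % |
|---|---|---|---|
| 10.0 | 2 | 3 | 94 |
| 20.0 | 0 | 2 | 88 |
| 30.0 | 3 | 1 | 87 |
| 50.0 | 1 | 4 | 73 |
| 60.0 | 5 | 4 | 70 |
| 90.0 | 5 | 6 | 63 |

(scatter of a reading: 2 percentage points)

- which flask leads in share of target in target plus side product A ("all alike" within 1.5 percentage points) (alder / birch / oak / larch / all alike)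
- share of target in target plus side product A at the end, alder
- share of target in target plus side product A at the end, birch
- share of target in target plus side product A at the end, oak
- share of target in target plus side product A at the end, larch

- the analysis behind the earlier runs scatters by 2 percentage points, standard deviation
- the earlier runs do not show what temperature does; that part of a forecast is a guess

Target takes up coupling partner, and side product A, I assume, does not. So their ratio, the selectivity factor, should follow how much partner a molecule of starting material meets. With scatter of 2 percentage points on such small peaks, the noon and winter readings show no clear difference in this ratio.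

They do show something else. Starting material fades alike at both partner levels: noon holds 70% at 60.0 s, winter 69% at 1.00 min. Oak's starting material should therefore fade as winter's does, whatever partner has arrived. Winter's 29% at 5.00 min reads as a lifetime of 4.04 min, shorter than oak's feed of 6.0 min.

Two limits bound oak. With a feed far shorter than the lifetime, oak is larch, and the fraction met is one. With a feed far longer, that fraction shrinks towards lifetime over feed time. Between them, the lifetime over the feed time is multiplied by the part of starting material gone when the feed ends, here 77.4%. For oak that gives 0.521, and this number is the seen partner, the mean fraction of a charge present over the life of the starting material.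

Winter's last three readings pool to a ratio of 0.531, a share of 34.7%. Alder, birch and larch hold the whole partner charge from the start, so I put them near that and leave them unranked, since a cold start is a guess. Scaled down by oak's seen partner, winter's ratio gives oak a share of 21.7%, below winter's.

The forecast differs on oak: 39% for alder, 40% for birch, 33% for oak and 34% for larch, with birch ahead and “Oak should be similar or slightly lower”.

The flasks give 41.3% in alder, 39.2% in birch, 23.1% in oak and 33.0% in larch, so alder leads.

    starting material + coupling partner → target (k = 0.00180 M⁻¹ s⁻¹, Ea = 67.0 kJ mol⁻¹)
    starting material → side product A (k = 9.40 × 10⁻⁴ s⁻¹, Ea = 92.0 kJ mol⁻¹)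
    2 starting material → side product B (k = 0.0270 M⁻¹ s⁻¹, Ea = 67.0 kJ mol⁻¹)
    target → over-reaction product A (k = 4.00 × 10⁻⁴ s⁻¹, Ea = 99.0 kJ mol⁻¹)
    target → over-reaction product B (k = 6.70 × 10⁻⁷ s⁻¹, Ea = 123 kJ mol⁻¹)
    coupling partner → decomposed reagent (k = 0.00150 s⁻¹, Ea = 100 kJ mol⁻¹)
    (constants at 50 °C)

Oak's ratio over larch's comes to 0.610, against my seen partner of 0.521. The neighbour of alder starts with 0.83 M of coupling partner, which is 1.69 charges, and that is its seen partner. Alder's ratio of 0.702 scaled by this becomes 1.19, a share of 54.3%. The neighbour of alder gives 54.8%.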